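**Plan**

- Retrosynthesis, in order: (i) the quinone goes back to its bis-methyl ether; (ii) the C3=C4 double bond of the furan-2(5H)-one ring is cut by ring-closing olefin metathesis; (iii) the C5–O1 ester bond is cut (asymmetric SN2′ esterification of a Z-allylic imidate by a 2-alkylacrylic acid); (iv) the chain is cut between the alkyne carbon and the allylic CH2 (sp–sp3 coupling); (v) the aryl–CH2 bond is cut.
- Forward: the arene and geranyl bromide are joined first, the chain terminus is oxidised and extended by propargyl alcohol, the Z-allylic imidate is esterified with the acrylic acid (made separately from phosphonoacetate), and the lactone is closed. The six-membered ring is bought as an arene and becomes the quinone in the last step.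
- Stereochemistry: the single stereocenter (C5 of the lactone, R) is set by catalyst control in step 12. The two chain alkenes are E, one from geranyl bromide and one from E-selective allylic oxidation. The ring alkene is cis by ring constraint.
- Enabling feature: in the lactone ring O1–C2(=O)–C3=C4–C5, C3 carries only the homoprenyl CH2 and C4 only H, and the O1–C2 ester ties C3 to C5. Both alkene carbons can therefore be the =CH2-bearing carbons of an acyclic allyl 2-alkylacrylate, the only mono- and 1,1-disubstituted alkenes beside three trisubstituted ones.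
- This polarity-neutral union avoids the configurationally labile α-acyloxy aldehyde that a carbonyl condensation at the same bond would need.

Key step: step 13

Remark: the configuration given at the lactone carbon corresponds to R (O > ring CH= > chain CH2 > H), and the route is laid out for this enantiomer.

**Step 1**
Reactants: 1 4-methoxy-2-methylphenol
Product: 2 2-bromo-4-methoxy-6-methylphenol
Conditions: NBS, i-Pr2NH (10 mol%), CH2Cl2, 0 °C
Reagents that add atoms: N-bromosuccinimide, O=C1CCC(=O)N1Br
Why: Electrophilic aromatic bromination is directed by the free hydroxyl, whose only open ortho or para position is C6 (para is taken by OMe, the other ortho by Me), and amine-catalysed NBS bromination of phenols is ortho-selective.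

**Step 2**
Reactants: 2 2-bromo-4-methoxy-6-methylphenol
Product: 3 1-bromo-2,5-dimethoxy-3-methylbenzene
Conditions: MeI, K2CO3, acetone, reflux
Reagents that add atoms: iodomethane, CI
Why: Williamson ether synthesis caps the hydroquinone as its bis-methyl ether, the masked oxidation level of the quinone that is released in step 14.

**Step 3**
Reactants: 3 1-bromo-2,5-dimethoxy-3-methylbenzene; 4 geranyl bromide
Product: 6 1-[(2E)-3,7-dimethylocta-2,6-dienyl]-2,5-dimethoxy-3-methylbenzene, via aryllithium 5 (not isolated)
Conditions: n-BuLi, THF, −78 °C; then CuBr·SMe2 (10 mol%) and 4, −78 °C to rt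
Reagents that add atoms: none
Why: Bromine–lithium exchange followed by copper-catalysed SN2 allylation of the aryllithium at the primary carbon of the allylic bromide (the SN2′ site is fully substituted) joins arene and chain with the 2E alkene of geranyl bromide retained.

**Step 4**
Reactants: 6 1-[(2E)-3,7-dimethylocta-2,6-dienyl]-2,5-dimethoxy-3-methylbenzene
Product: 7 (2E,6E)-8-(2,5-dimethoxy-3-methylphenyl)-2,6-dimethylocta-2,6-dien-1-ol
Conditions: SeO2 (0.3 equiv), t-BuOOH (70% aq., 3 equiv), salicylic acid (10 mol%), CH2Cl2, 0 °C to rt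
Reagents that add atoms: selenium dioxide, O=[Se]=O; tert-butyl hydroperoxide, CC(C)(C)OO
Why: Riley allylic oxidation (ene reaction of SeO2, then [2,3]-sigmatropic shift of the allylseleninic acid) should favour the terminal isopropylidene group, the least hindered trisubstituted alkene, and within it the methyl trans to the chain, which gives the 2E primary allylic alcohol while t-BuOOH turns selenium over.

**Step 5**
Reactants: 7 (2E,6E)-8-(2,5-dimethoxy-3-methylphenyl)-2,6-dimethylocta-2,6-dien-1-ol
Product: 8 1-[(2E,6E)-8-bromo-3,7-dimethylocta-2,6-dienyl]-2,5-dimethoxy-3-methylbenzene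
Conditions: CBr4, PPh3, CH2Cl2, 0 °C
Reagents that add atoms: tetrabromomethane, BrC(Br)(Br)Br
Why: Appel bromination displaces the oxyphosphonium by bromide at the primary carbon (SN2), so neither allylic transposition nor loss of the E geometry is expected at 0 °C.

**Step 6**
Reactants: 8 1-[(2E,6E)-8-bromo-3,7-dimethylocta-2,6-dienyl]-2,5-dimethoxy-3-methylbenzene; 9 propargyl alcohol
Product: 10 (5E,9E)-11-(2,5-dimethoxy-3-methylphenyl)-5,9-dimethylundeca-5,9-dien-2-yn-1-ol
Conditions: CuI (20 mol%), NaI, Cs2CO3, DMF, rt
Reagents that add atoms: none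
Why: Copper-catalysed alkylation of the in situ copper acetylide (C(sp)–C(sp3) coupling) takes place at the unhindered primary allylic carbon and tolerates the free hydroxyl, which gives the skipped enyne with the E alkene intact.

**Step 7**
Reactants: 10 (5E,9E)-11-(2,5-dimethoxy-3-methylphenyl)-5,9-dimethylundeca-5,9-dien-2-yn-1-ol
Product: 11 (2Z,5E,9E)-11-(2,5-dimethoxy-3-methylphenyl)-5,9-dimethylundeca-2,5,9-trien-1-ol
Conditions: H2 (1 atm), Pd/CaCO3 poisoned with Pb(OAc)2 (Lindlar catalyst), quinoline, EtOAc, rt
Reagents that add atoms: none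
Why: Lindlar semi-hydrogenation adds H2 syn across the alkyne on the poisoned surface to give the 2Z alkene that step 12 needs for high enantioselectivity, and trisubstituted alkenes are not reduced under these conditions.

**Step 8**
Reactants: 11 (2Z,5E,9E)-11-(2,5-dimethoxy-3-methylphenyl)-5,9-dimethylundeca-2,5,9-trien-1-ol
Product: 12 (2Z,5E,9E)-11-(2,5-dimethoxy-3-methylphenyl)-5,9-dimethylundeca-2,5,9-trienyl 2,2,2-trichloroacetimidate
Conditions: Cl3CCN, DBU (10 mol%), CH2Cl2, 0 °C
Reagents that add atoms: trichloroacetonitrile, N#CC(Cl)(Cl)Cl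
Why: Base-catalysed addition of the alkoxide to the nitrile (trichloroacetimidate formation) installs the leaving group whose nitrogen binds the palladium catalyst in step 12, and the imidate is used without heating so that its thermal [3,3] shift to the amide does not start.

**Step 9**
Reactants: 13 triethyl phosphonoacetate; 14 5-bromo-2-methylpent-2-ene
Product: 16 ethyl 2-(diethoxyphosphoryl)-6-methylhept-5-enoate, via sodium phosphonoacetate enolate 15 (not isolated)
Conditions: NaH, THF/DMSO, 0 °C; then 14, 60 °C
Reagents that add atoms: none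
Why: SN2 alkylation of the stabilised phosphonoacetate anion with a primary homoallylic bromide places the homoprenyl chain on the future C3 of the lactone.

**Step 10**
Reactants: 16 ethyl 2-(diethoxyphosphoryl)-6-methylhept-5-enoate
Product: 17 ethyl 6-methyl-2-methylidenehept-5-enoate
Conditions: aq. CH2O (37%), K2CO3, THF, rt to 50 °C
Reagents that add atoms: formaldehyde, C=O
Why: Horner–Wadsworth–Emmons olefination with formaldehyde converts the alkylated phosphonate into the 2-substituted acrylate, whose =CH2 is later lost as ethene.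

**Step 11**
Reactants: 17 ethyl 6-methyl-2-methylidenehept-5-enoate
Product: 19 6-methyl-2-methylidenehept-5-enoic acid, via lithium carboxylate 18 (not isolated)
Conditions: LiOH·H2O, THF/H2O, rt; then 1 M HCl
Reagents that add atoms: lithium hydroxide, [Li+].[OH-]
Why: Saponification of the ethyl ester at room temperature gives the free acid without conjugate addition to the hindered 2-alkylacrylate.

**Step 12**
Reactants: 12 (2Z,5E,9E)-11-(2,5-dimethoxy-3-methylphenyl)-5,9-dimethylundeca-2,5,9-trienyl 2,2,2-trichloroacetimidate; 19 6-methyl-2-methylidenehept-5-enoic acid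
Product: 20 (3R,5E,9E)-11-(2,5-dimethoxy-3-methylphenyl)-5,9-dimethylundeca-1,5,9-trien-3-yl 6-methyl-2-methylidenehept-5-enoate
Conditions: (Rp,S)-[COP-OAc]2, that is di-μ-acetato-bis[(η5-(S)-(pR)-2-(4′-isopropyl-2′-oxazolinyl)cyclopentadienyl-1-C,3′-N)(η4-tetraphenylcyclobutadiene)cobalt]dipalladium (1 mol%), 19 (3 equiv), CH2Cl2, 23 °C
Reagents that add atoms: none
Why: Catalytic asymmetric SN2′ allylic esterification: the imidate nitrogen binds divalent palladium of the planar-chiral palladacycle, the Z alkene coordinates on one enantioface, the carboxylic acid attacks C3 anti to palladium and syn-deoxypalladation expels trichloroacetamide, so the C3 stereocenter is set by the catalyst, the (Rp,S) antipode being the one expected to deliver the 3R branched ester from a (Z)-2-alkenyl imidate.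

**Step 13**
Reactants: 20 (3R,5E,9E)-11-(2,5-dimethoxy-3-methylphenyl)-5,9-dimethylundeca-1,5,9-trien-3-yl 6-methyl-2-methylidenehept-5-enoate
Product: 21 (5R)-5-[(2E,6E)-8-(2,5-dimethoxy-3-methylphenyl)-2,6-dimethylocta-2,6-dienyl]-3-(4-methylpent-3-enyl)furan-2(5H)-one
Conditions: second-generation Grubbs catalyst (H2IMes)(PCy3)Cl2Ru=CHPh (5–10 mol%), 1,4-benzoquinone (10 mol%), CH2Cl2 (0.005 M), reflux
Reagents that add atoms: none
Why: Ring-closing olefin metathesis by the Chauvin mechanism: the ruthenium benzylidene loads on the monosubstituted vinyl group, the new alkylidene undergoes [2+2] cycloaddition with the 1,1-disubstituted acrylate alkene held close by the ester, and cycloreversion releases the butenolide and Ru=CH2, with ethene leaving the solution. The closest known reaction type is the ring-closing metathesis of 2-substituted acrylates of secondary allylic alcohols to 3-substituted furan-2(5H)-ones. The one ring closed is the five-membered lactone, formed by joining C3 and C4 as a ring-enforced cis trisubstituted alkene, with both new sp2 carbons endocyclic and the O1–C2(=O) ester as the tether already in place. No new stereocenter arises, and C5 should keep its R configuration because the step is neutral and the allylic C–O bond is not ionised. The selectivity needed is site selectivity among five C=C bonds, and substitution secures it: only the vinyl and acrylate alkenes are mono- and 1,1-disubstituted, whereas the three trisubstituted alkenes react far more slowly and could close only four-membered or eight-membered and larger rings. Benzoquinone is added to suppress ruthenium hydride migration of the skipped double bonds, and high dilution disfavours cross-metathesis.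

**Step 14**
Reactants: 21 (5R)-5-[(2E,6E)-8-(2,5-dimethoxy-3-methylphenyl)-2,6-dimethylocta-2,6-dienyl]-3-(4-methylpent-3-enyl)furan-2(5H)-one
Product: 22 yezoquinolide
Conditions: (NH4)2Ce(NO3)6 (2.5 equiv), MeCN/H2O (2:1), 0 °C
Reagents that add atoms: water, O
Why: Oxidative demethylation by tetravalent cerium (two one-electron oxidations of the electron-rich 1,4-dimethoxyarene, water adding at the ipso carbons and methanol leaving) should give the para-quinone, while the isolated trisubstituted alkenes, the butenolide and the C5 stereocenter are not touched in a short, cold reaction.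

**Compound list**

1 | 4-methoxy-2-methylphenol | COc1ccc(O)c(C)c1 | starting material
2 | 2-bromo-4-methoxy-6-methylphenol | Brc1cc(OC)cc(C)c1O | intermediate
3 | 1-bromo-2,5-dimethoxy-3-methylbenzene | Brc1cc(OC)cc(C)c1OC | intermediate
4 | geranyl bromide, (2E)-1-bromo-3,7-dimethylocta-2,6-diene | CC(C)=CCC/C(C)=C/CBr | starting material
5 | (2,5-dimethoxy-3-methylphenyl)lithium (not isolated) | [Li]c1cc(OC)cc(C)c1OC | intermediate
6 | 1-[(2E)-3,7-dimethylocta-2,6-dienyl]-2,5-dimethoxy-3-methylbenzene | CC(C)=CCC/C(C)=C/Cc1cc(OC)cc(C)c1OC | intermediate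
7 | (2E,6E)-8-(2,5-dimethoxy-3-methylphenyl)-2,6-dimethylocta-2,6-dien-1-ol | OC/C(C)=C/CC/C(C)=C/Cc1cc(OC)cc(C)c1OC | intermediate
8 | 1-[(2E,6E)-8-bromo-3,7-dimethylocta-2,6-dienyl]-2,5-dimethoxy-3-methylbenzene | BrC/C(C)=C/CC/C(C)=C/Cc1cc(OC)cc(C)c1OC | intermediate
9 | propargyl alcohol (prop-2-yn-1-ol) | OCC#C | starting material
10 | (5E,9E)-11-(2,5-dimethoxy-3-methylphenyl)-5,9-dimethylundeca-5,9-dien-2-yn-1-ol | OCC#CC/C(C)=C/CC/C(C)=C/Cc1cc(OC)cc(C)c1OC | intermediate
11 | (2Z,5E,9E)-11-(2,5-dimethoxy-3-methylphenyl)-5,9-dimethylundeca-2,5,9-trien-1-ol | OC/C=C\C/C(C)=C/CC/C(C)=C/Cc1cc(OC)cc(C)c1OC | intermediate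
12 | (2Z,5E,9E)-11-(2,5-dimethoxy-3-methylphenyl)-5,9-dimethylundeca-2,5,9-trienyl 2,2,2-trichloroacetimidate | ClC(Cl)(Cl)C(=N)OC/C=C\C/C(C)=C/CC/C(C)=C/Cc1cc(OC)cc(C)c1OC | intermediate
13 | triethyl phosphonoacetate | CCOC(=O)CP(=O)(OCC)OCC | starting material
14 | 5-bromo-2-methylpent-2-ene | CC(C)=CCCBr | starting material
15 | sodium enolate of triethyl phosphonoacetate (not isolated) | CCOC(=O)[CH-]P(=O)(OCC)OCC.[Na+] | intermediate
16 | ethyl 2-(diethoxyphosphoryl)-6-methylhept-5-enoate (racemic) | CCOC(=O)C(CCC=C(C)C)P(=O)(OCC)OCC | intermediate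
17 | ethyl 6-methyl-2-methylidenehept-5-enoate | CCOC(=O)C(=C)CCC=C(C)C | intermediate
18 | lithium 6-methyl-2-methylidenehept-5-enoate (not isolated) | [Li+].[O-]C(=O)C(=C)CCC=C(C)C | intermediate
19 | 6-methyl-2-methylidenehept-5-enoic acid | OC(=O)C(=C)CCC=C(C)C | intermediate
20 | (3R,5E,9E)-11-(2,5-dimethoxy-3-methylphenyl)-5,9-dimethylundeca-1,5,9-trien-3-yl 6-methyl-2-methylidenehept-5-enoate | C=C[C@@H](C/C(C)=C/CC/C(C)=C/Cc1cc(OC)cc(C)c1OC)OC(=O)C(=C)CCC=C(C)C | intermediate
21 | (5R)-5-[(2E,6E)-8-(2,5-dimethoxy-3-methylphenyl)-2,6-dimethylocta-2,6-dienyl]-3-(4-methylpent-3-enyl)furan-2(5H)-one | CC(C)=CCCC1=C[C@@H](C/C(C)=C/CC/C(C)=C/Cc2cc(OC)cc(C)c2OC)OC1=O | intermediate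
22 | yezoquinolide, 2-methyl-6-[(2E,6E)-3,7-dimethyl-8-[(2R)-4-(4-methylpent-3-enyl)-5-oxo-2,5-dihydrofuran-2-yl]octa-2,6-dienyl]cyclohexa-2,5-diene-1,4-dione | CC(C)=CCCC1=C[C@@H](C/C(C)=C/CC/C(C)=C/CC2=CC(=O)C=C(C)C2=O)OC1=O | target

**Step count and risks**

Total steps: 14. Longest linear sequence: 11 (steps 1–8 and 12–14); steps 9–11 make the acid partner.

Step 12 is the most exposed. The α-branched acrylic acid may attack slowly, the skipped diene may compete for the palladium centre, and enantio- or branched/linear control may erode. The fallback sets the stereocenter by reagent-controlled epoxidation; it sets out from 10 and comes back at 20. Reduction of 10 with NaAlH2(OCH2CH2OMe)2 in THF should give the (2E,5E,9E)-allylic alcohol F1. Sharpless asymmetric epoxidation (Ti(OiPr)4, D-(−)-diisopropyl tartrate, t-BuOOH, 4 Å sieves, CH2Cl2, −20 °C) should give the (2R,3R)-epoxy alcohol F2. I2, PPh3 and imidazole should convert it into the epoxy iodide F3. Zinc dust in AcOH/EtOH should open F3 reductively to the (R)-allylic alcohol F4, with the carbinol C–O bond untouched. Steglich esterification of F4 with 19 (DCC, DMAP, CH2Cl2) gives 20.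

Step 13 may stall at the hindered acrylate, ruthenium hydrides may move the skipped double bonds, or the catalyst may be drawn into the trisubstituted alkenes. The fallback closes the same C3=C4 bond by an intramolecular Horner–Wadsworth–Emmons reaction; it sets out from 10 by way of F1 and comes back at 21. Sharpless epoxidation of F1 with L-(+)-diisopropyl tartrate should give the (2S,3S)-epoxy alcohol F5. Selective saponification of 16 (NaOH, EtOH/H2O, rt) gives the phosphono acid F6. Opening of F5 by F6 at C3 with inversion, mediated by Ti(OiPr)4, should give the (2S,3R)-3-acyloxy-1,2-diol F7. NaIO4 in THF/H2O should cleave the diol to the (R)-α-acyloxy aldehyde F8. LiCl and DBU in MeCN at 0 °C (Masamune–Roush conditions) should close the ring to 21.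

Step 4 may suffer over-oxidation to the enal, or competing attack at the internal alkene or at the benzylic-allylic CH2. The fallback replaces the ene oxidation by olefin cross-metathesis; it sets out from 6 and comes back at 7. Methacrolein in excess and the second-generation Hoveyda–Grubbs catalyst (H2IMes)Cl2Ru=CH(C6H4-2-OiPr) in CH2Cl2 at 40 °C should exchange the terminal isopropylidene group for the (2E)-2-methyl enal F9, with loss of 2-methylpropene. Luche reduction (NaBH4, CeCl3·7H2O, MeOH, 0 °C) then gives 7.

**Further compounds**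

F1 | step 12 | (2E,5E,9E)-11-(2,5-dimethoxy-3-methylphenyl)-5,9-dimethylundeca-2,5,9-trien-1-ol | OC/C=C/C/C(C)=C/CC/C(C)=C/Cc1cc(OC)cc(C)c1OC
F2 | step 12 | [(2R,3R)-3-[(2E,6E)-8-(2,5-dimethoxy-3-methylphenyl)-2,6-dimethylocta-2,6-dienyl]oxiran-2-yl]methanol | OC[C@H]1O[C@@H]1C/C(C)=C/CC/C(C)=C/Cc2cc(OC)cc(C)c2OC
F3 | step 12 | (2S,3R)-2-(iodomethyl)-3-[(2E,6E)-8-(2,5-dimethoxy-3-methylphenyl)-2,6-dimethylocta-2,6-dienyl]oxirane | IC[C@H]1O[C@@H]1C/C(C)=C/CC/C(C)=C/Cc2cc(OC)cc(C)c2OC
F4 | step 12 | (3R,5E,9E)-11-(2,5-dimethoxy-3-methylphenyl)-5,9-dimethylundeca-1,5,9-trien-3-ol | C=C[C@@H](C/C(C)=C/CC/C(C)=C/Cc1cc(OC)cc(C)c1OC)O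
F5 | step 13 | [(2S,3S)-3-[(2E,6E)-8-(2,5-dimethoxy-3-methylphenyl)-2,6-dimethylocta-2,6-dienyl]oxiran-2-yl]methanol | OC[C@@H]1O[C@H]1C/C(C)=C/CC/C(C)=C/Cc2cc(OC)cc(C)c2OC
F6 | step 13 | 2-(diethoxyphosphoryl)-6-methylhept-5-enoic acid | OC(=O)C(CCC=C(C)C)P(=O)(OCC)OCC
F7 | step 13 | (2S,3R,5E,9E)-11-(2,5-dimethoxy-3-methylphenyl)-1,2-dihydroxy-5,9-dimethylundeca-5,9-dien-3-yl 2-(diethoxyphosphoryl)-6-methylhept-5-enoate | OC[C@H](O)[C@@H](C/C(C)=C/CC/C(C)=C/Cc1cc(OC)cc(C)c1OC)OC(=O)C(CCC=C(C)C)P(=O)(OCC)OCC
F8 | step 13 | (2R,4E,8E)-10-(2,5-dimethoxy-3-methylphenyl)-4,8-dimethyl-1-oxodeca-4,8-dien-2-yl 2-(diethoxyphosphoryl)-6-methylhept-5-enoate | O=C[C@@H](C/C(C)=C/CC/C(C)=C/Cc1cc(OC)cc(C)c1OC)OC(=O)C(CCC=C(C)C)P(=O)(OCC)OCC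
F9 | step 4 | (2E,6E)-8-(2,5-dimethoxy-3-methylphenyl)-2,6-dimethylocta-2,6-dienal | O=C/C(C)=C/CC/C(C)=C/Cc1cc(OC)cc(C)c1OC
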